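The plan rests on cutting the C7–C11 bond of the γ-lactone (ring O–C6–C7–C11–C12) fused to the ten-membered carbocycle C1–C10. A rhodium carbene at C11, tethered through the C6 ester oxygen, lies 1,5 to the C7 methylene; insertion into one C7–H bond forms C7–C11, closes the lactone and sets the trans C6/C7 fusion in a single operation, and leaves a phosphonate for late methylenation. The precursor is the complete ten-membered ring (cis-4,5-epoxide, C8 angelate, C9 acetate, C10 ester, C2 silyl ether) carrying a diazophosphonoacetate on O6; it is assembled by a boron aldol union of two fragments and ring-closing metathesis at C1=C10.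

Key step: step 20

Remark: germacrane locants are used throughout (ring C1–C10, C11–C13 lactone carbons, C14 the ester carbon on C10, C15 the methyl on C4). The configuration planned for is 2S,4R,5S,6S,7R,8S,9S, with a cis-4,5-epoxide (C3 and C6 on the same side) and a C1=C10 alkene that is cis within the ring (C2 and C9 on the same side, CIP E).

**Fragment A (C1–C6)**

Step 1
Reactants: 1 (S)-epichlorohydrin
Product: 2 (S)-1-chloropent-4-yn-2-ol
Conditions: HC≡CLi (acetylene, n-BuLi), BF3·OEt2, THF, −78 °C
Reagents that add atoms: lithium acetylide, [Li+].[C-]#C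
Why: Yamaguchi-type BF3-promoted alkynylation, in which the acetylide opens the epoxide at its unsubstituted carbon by SN2 attack so that the C–O bond of the stereocentre (future C2) is untouched and, at −78 °C, the fluoroborate-bound alkoxide does not displace chloride.

Step 2
Reactants: 2 (S)-1-chloropent-4-yn-2-ol
Product: 4 (S)-hex-1-en-5-yn-3-ol, via (S)-2-propargyloxirane 3 (not isolated)
Conditions: Me3S+ I−, n-BuLi (excess), THF, −20 °C to rt
Reagents that add atoms: trimethylsulfonium iodide, C[S+](C)C.[I-]
Why: Epoxide-to-allylic-alcohol homologation with dimethylsulfonium methylide: the base first closes the chlorohydrin to terminal epoxide 3, the ylide opens it at CH2 and the resulting sulfonium alkoxide loses Me2S by β-elimination, all without breaking the C–O bond at the stereocentre, whose configuration is therefore kept.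

Step 3
Reactants: 4 (S)-hex-1-en-5-yn-3-ol
Product: 5 (S)-3-(tert-butyldimethylsilyloxy)hex-1-en-5-yne
Conditions: TBSCl, imidazole, DMF, rt
Reagents that add atoms: tert-butyldimethylsilyl chloride, CC(C)(C)[Si](C)(C)Cl
Why: Standard imidazole-promoted silylation of the only hydroxyl; the TBS ether is carried to the last step, where it also keeps O–H insertion out of the carbene step.

Step 4
Reactants: 5 (S)-3-(tert-butyldimethylsilyloxy)hex-1-en-5-yne
Product: 6 (S)-5-(tert-butyldimethylsilyloxy)hept-6-en-2-yn-1-ol
Conditions: n-BuLi, THF, −78 °C; (CH2O)n, −78 °C to rt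
Reagents that add atoms: paraformaldehyde (as formaldehyde), C=O
Why: Acetylide hydroxymethylation: the terminal alkyne C–H is by far the most acidic site and its lithium salt adds to formaldehyde, creating no stereocentre.

Step 5
Reactants: 6 (S)-5-(tert-butyldimethylsilyloxy)hept-6-en-2-yn-1-ol
Product: 7 (2Z,5S)-5-(tert-butyldimethylsilyloxy)-3-methylhepta-2,6-dien-1-ol
Conditions: Fe(acac)3 (15 mol %), MeMgBr (4 equiv), THF, −78 to 0 °C
Reagents that add atoms: methylmagnesium bromide, C[Mg]Br
Why: Alkoxide-directed iron-catalysed syn-carbomagnesiation of a propargylic alcohol, which places the methyl group on the distal alkyne carbon (C4) and leaves a chelated vinylmagnesium at C5 that is protonated on work-up, so that the chain and CH2OH end up cis (Z), the geometry the cis-4,5-epoxide needs.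

Step 6
Reactants: 7 (2Z,5S)-5-(tert-butyldimethylsilyloxy)-3-methylhepta-2,6-dien-1-ol
Product: 8 epoxy alcohol [(2S,3R)-3-[(2S)-2-(tert-butyldimethylsilyloxy)but-3-en-1-yl]-3-methyloxiran-2-yl]methanol
Conditions: Ti(OiPr)4 (10 mol %), diethyl L-(+)-tartrate (12 mol %), t-BuOOH, 4 Å MS, CH2Cl2, −20 °C
Reagents that add atoms: tert-butyl hydroperoxide, CC(C)(C)OO
Why: Katsuki–Sharpless asymmetric epoxidation, in which the titanium–L-(+)-tartrate peroxide delivers oxygen to the allylic alcohol face that gives the (2S,3R)-epoxy alcohol from a Z-trisubstituted substrate (as with nerol), i.e. 4R,5S, while the silylated vinyl carbinol is not a substrate.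

Step 7
Reactants: 8 epoxy alcohol
Product: 9 epoxy aldehyde (2R,3R)-3-[(2S)-2-(tert-butyldimethylsilyloxy)but-3-en-1-yl]-3-methyloxirane-2-carbaldehyde
Conditions: TEMPO (10 mol %), PhI(OAc)2, CH2Cl2, rt
Reagents that add atoms: none
Why: TEMPO/PhI(OAc)2 (oxoammonium) oxidation takes the primary alcohol to the aldehyde without over-oxidation or epoxide opening, and the α-epoxy aldehyde is used at once.

**Fragment B (C7–C10, C14)**

Step 8
Reactants: 10 methacrolein; 11 methyl acrylate
Product: 12 methyl (±)-3-hydroxy-4-methyl-2-methylidenepent-4-enoate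
Conditions: DABCO (30 mol %), neat, rt
Reagents that add atoms: none
Why: Morita–Baylis–Hillman reaction, in which DABCO adds to the acrylate, the resulting enolate adds 1,2 to the enal carbonyl and the amine is expelled, giving the racemic carbinol that holds the future C9, C10 and C14.

Step 9
Reactants: 12 methyl (±)-3-hydroxy-4-methyl-2-methylidenepent-4-enoate
Product: 13 methyl (R)-3-hydroxy-4-methyl-2-methylidenepent-4-enoate
Conditions: Ti(OiPr)4 (10 mol %), D-(−)-diisopropyl tartrate (15 mol %), t-BuOOH (0.6 equiv), 4 Å MS, CH2Cl2, −20 °C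
Reagents that add atoms: none
Why: Sharpless kinetic resolution of a secondary allylic alcohol: with the D-(−)-tartrate the S carbinol is epoxidised at its electron-rich isopropenyl group much faster than the R carbinol, so that running to slightly more than half conversion should leave the R alcohol (the future 9S centre), the acrylate alkene being inert to the titanium peroxide.

Step 10
Reactants: 13 methyl (R)-3-hydroxy-4-methyl-2-methylidenepent-4-enoate
Product: 14 methyl (R)-3-acetoxy-4-methyl-2-methylidenepent-4-enoate
Conditions: Ac2O, pyridine, DMAP (5 mol %), CH2Cl2, 0 °C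
Reagents that add atoms: acetic anhydride, CC(=O)OC(C)=O
Why: DMAP-catalysed acetylation of the only hydroxyl installs the C9 acetate of the target before any other hydroxyl exists, which removes the need to tell the C8 and C9 oxygens apart later.

Step 11
Reactants: 14 methyl (R)-3-acetoxy-4-methyl-2-methylidenepent-4-enoate
Product: 15 methyl (S)-3-acetoxy-2-methylidene-4-oxopentanoate
Conditions: O3, CH2Cl2, −78 °C (Sudan Red 7B end point); Me2S
Reagents that add atoms: ozone, [O-][O+]=O
Why: Ozonolysis with reductive work-up, in which ozone attacks the electron-rich 1,1-disubstituted alkene far faster than the electron-poor acrylate and so unmasks the methyl ketone (C8 carbonyl, C7 methyl) next to the untouched acetoxy stereocentre.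

**Union, ring closure and end game**

Step 12
Reactants: 15 methyl (S)-3-acetoxy-2-methylidene-4-oxopentanoate; 9 epoxy aldehyde
Product: 17 open-chain aldol (2S,4R,5S,6S,9S; C6 hydroxyl; C8 ketone), via dicyclohexylboron enolate 16 (not isolated)
Conditions: (c-C6H11)2BCl, Et3N, Et2O, −78 °C; then 9, −78 to −20 °C; H2O2, pH 7 buffer, MeOH, 0 °C
Reagents that add atoms: none
Why: Boron-mediated aldol reaction: the dialkylboron chloride and amine enolise α-acyloxy ketones kinetically on the side away from the oxygenated carbon, here the C7 methyl, and the enolate adds through a closed six-membered transition state to the aldehyde face anti to the epoxide C–O bond (Felkin–Anh), which should give the 5,6-anti carbinol, 6S, without touching C9.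

Step 13
Reactants: 17 open-chain aldol
Product: 18 C6 triethylsilyl ether of the aldol (C8 ketone)
Conditions: TESCl, imidazole, CH2Cl2, 0 °C
Reagents that add atoms: triethylsilyl chloride, CC[Si](CC)(CC)Cl
Why: Imidazole-promoted silylation under near-neutral conditions caps the C6 hydroxyl without retro-aldol or β-elimination, TES being chosen because it can be removed later beside the C2 TBS ether.

Step 14
Reactants: 18 C6 triethylsilyl ether (C8 ketone)
Product: 19 (8S)-alcohol (C6 OTES, C9 OAc)
Conditions: (R)-2-methyl-CBS-oxazaborolidine (20 mol %), catecholborane, toluene, −78 °C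
Reagents that add atoms: none
Why: Corey–Bakshi–Shibata reduction, in which the (R)-oxazaborolidine delivers hydride to the ketone face that gives 8S when the branched C9 side acts as the large group, a sense that coincides with the polar Felkin–Anh preference of the α-acetoxy ketone (hydride anti to the C9–O bond) and so should give the 8,9-syn alcohol, while catecholborane at −78 °C leaves acrylate, vinyl group and esters alone.

Step 15
Reactants: 19 (8S)-alcohol; 20 angelic acid
Product: 22 C8 angelate (C6 OTES, C9 OAc), via angelic 2,4,6-trichlorobenzoic anhydride 21 (not isolated)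
Conditions: 20, 2,4,6-trichlorobenzoyl chloride, Et3N, toluene, rt; then 19, 75 °C
Reagents that add atoms: none
Why: Mixed-anhydride acylation of Yamaguchi type run without a nucleophilic catalyst: the alcohol attacks the less hindered angeloyl carbonyl of pre-formed anhydride 21, and leaving out DMAP avoids the angelate-to-tiglate isomerisation, C8 keeping its configuration because only the O–H bond is broken.

Step 16
Reactants: 22 C8 angelate (C6 OTES)
Product: 23 C6 alcohol (C8 angelate, C9 acetate, C2 OTBS)
Conditions: PPTS (20 mol %), MeOH–CH2Cl2, 0 °C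
Reagents that add atoms: none
Why: Acid-catalysed methanolysis removes the secondary TES ether selectively, the bulkier TBS ether, the epoxide and the three esters being stable to PPTS at 0 °C.

Step 17
Reactants: 23 C6 alcohol; 24 diethylphosphonoacetic acid
Product: 25 open-chain C6 phosphonoacetate (diene for ring closure)
Conditions: DCC, DMAP (10 mol %), CH2Cl2, 0 °C to rt
Reagents that add atoms: none
Why: Steglich esterification acylates the C6 hydroxyl with the phosphonoacetic acid under mild conditions, with retention at C6 because the C–O bond is not broken.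

Step 18
Reactants: 25 open-chain C6 phosphonoacetate
Product: 26 ten-membered ring C6 phosphonoacetate (C1=C10 alkene, C7 methylene)
Conditions: second-generation Hoveyda–Grubbs catalyst (15 mol %), toluene (1 mM), 80 °C, slow addition
Reagents that add atoms: none
Why: Ring-closing metathesis: the ruthenium carbene forms at the monosubstituted C1 vinyl group and closes onto the gem-disubstituted acrylate with loss of ethylene, a ten-membered ring accommodating only the alkene with C2 and C9 cis (CIP E, as in the target), and the cis-epoxide and the oxygenated stereocentres favouring a folded chain, while phosphonate, esters, epoxide and silyl ether are inert to the catalyst.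

Step 19
Reactants: 26 ten-membered ring C6 phosphonoacetate
Product: 27 ten-membered ring C6 diazophosphonoacetate (C7 methylene)
Conditions: p-ABSA, DBU, MeCN, 0 °C to rt
Reagents that add atoms: 4-acetamidobenzenesulfonyl azide, CC(=O)Nc1ccc(cc1)S(=O)(=O)N=[N+]=[N-]
Why: Regitz diazo transfer: DBU deprotonates the phosphonoacetate methylene, the only strongly acidic site, and the carbanion takes the N2 unit from the sulfonyl azide; the step follows the metathesis because diazo compounds are destroyed by ruthenium carbenes.

Step 20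
Reactants: 27 ten-membered ring C6 diazophosphonoacetate
Product: 28 trans-fused α-phosphono γ-lactone (6S,7R,11S)
Conditions: Rh2(OAc)4 (3 mol %), CH2Cl2 (5 mM), 40 °C, slow addition of 27
Reagents that add atoms: none
Why: Rh2(OAc)4, a divalent rhodium carboxylate, takes N2 from the diazo carbon C11 to give an electrophilic acceptor/acceptor carbene held on the C6 oxygen, which inserts into one C7–H bond through a concerted three-centre transition state with retention at C7 (closest known reaction type: rhodium-catalysed γ-lactone formation from diazoacetates and diazophosphonoacetates). The new ring O–C6–C7–C11–C12 closes in the 1,5 mode, the five-membered array C11–C12–O–C6–C7 being favoured over any larger one. C7 is set by the macrocycle: with C5 and C8 anti about the C6–C7 bond, as in 6,7-trans germacranolides, the hydrogen syn to the C6–O bond is the one reached, which gives the trans fusion (6S,7R), while C11 settles with phosphorus trans to C8 and is destroyed in the next step. Site selectivity comes from the substrate: the only other 1,5 C–H bond, at C5, is an epoxide C–H of high s-character, the 1,6 C–H at C8 is deactivated by the angeloyloxy group and C9–H by the acetate, and the C2 hydroxyl is silylated so that O–H insertion cannot occur. The C1=C10 and angelate alkenes are electron-poor and remote, so cyclopropanation is not expected, and slow addition at high dilution suppresses carbene dimerisation; attack of the carbene on the epoxide oxygen is the main residual risk.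

Step 21
Reactants: 28 trans-fused α-phosphono γ-lactone
Product: 29 α-methylene lactone, C2 TBS ether of the target
Conditions: KOtBu (1.0 equiv), THF, 0 °C; (CH2O)n, 0 °C to rt
Reagents that add atoms: paraformaldehyde (as formaldehyde), C=O
Why: Horner–Wadsworth–Emmons olefination with formaldehyde: the single equivalent of base is consumed by the acidic α-phosphono lactone, whose anion adds to formaldehyde and collapses to the exocyclic alkene and diethyl phosphate, which removes the C11 stereocentre and leaves C6 and C7 untouched.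

Step 22
Reactants: 29 α-methylene lactone, C2 TBS ether
Product: 30 target CNP0278274.1
Conditions: Et3N·3HF, MeCN, rt
Reagents that add atoms: none
Why: Fluoride-mediated desilylation with the mild, non-basic amine–HF complex cleaves only the Si–O bond at C2, conditions under which the epoxide, the α-methylene lactone and the three esters are expected to survive.

**Compound list**

1 | (S)-epichlorohydrin | ClC[C@@H]1CO1 | starting material
2 | (S)-1-chloropent-4-yn-2-ol | ClC[C@@H](O)CC#C | intermediate
3 | (S)-2-propargyloxirane | C#CC[C@H]1CO1 | intermediate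
4 | (S)-hex-1-en-5-yn-3-ol | C=C[C@@H](O)CC#C | intermediate
5 | (S)-3-(tert-butyldimethylsilyloxy)hex-1-en-5-yne | C=C[C@@H](O[Si](C)(C)C(C)(C)C)CC#C | intermediate
6 | (S)-5-(tert-butyldimethylsilyloxy)hept-6-en-2-yn-1-ol | C=C[C@@H](O[Si](C)(C)C(C)(C)C)CC#CCO | intermediate
7 | (2Z,5S)-5-(tert-butyldimethylsilyloxy)-3-methylhepta-2,6-dien-1-ol | C=C[C@@H](O[Si](C)(C)C(C)(C)C)C/C(C)=C\CO | intermediate
8 | [(2S,3R)-3-[(2S)-2-(tert-butyldimethylsilyloxy)but-3-en-1-yl]-3-methyloxiran-2-yl]methanol | C=C[C@@H](O[Si](C)(C)C(C)(C)C)C[C@@]1(C)O[C@H]1CO | intermediate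
9 | (2R,3R)-3-[(2S)-2-(tert-butyldimethylsilyloxy)but-3-en-1-yl]-3-methyloxirane-2-carbaldehyde | C=C[C@@H](O[Si](C)(C)C(C)(C)C)C[C@@]1(C)O[C@H]1C=O | intermediate
10 | methacrolein | C=C(C)C=O | starting material
11 | methyl acrylate | C=CC(=O)OC | starting material
12 | methyl (±)-3-hydroxy-4-methyl-2-methylidenepent-4-enoate | C=C(C)C(O)C(=C)C(=O)OC | intermediate
13 | methyl (R)-3-hydroxy-4-methyl-2-methylidenepent-4-enoate | C=C(C)[C@@H](O)C(=C)C(=O)OC | intermediate
14 | methyl (R)-3-acetoxy-4-methyl-2-methylidenepent-4-enoate | C=C(C)[C@@H](OC(C)=O)C(=C)C(=O)OC | intermediate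
15 | methyl (S)-3-acetoxy-2-methylidene-4-oxopentanoate | CC(=O)[C@@H](OC(C)=O)C(=C)C(=O)OC | intermediate
16 | methyl (S)-3-acetoxy-4-(dicyclohexylboranyloxy)-2-methylidenepent-4-enoate (boron enolate of 15) | C=C(OB(C1CCCCC1)C1CCCCC1)[C@@H](OC(C)=O)C(=C)C(=O)OC | intermediate
17 | methyl (3S,6S)-3-acetoxy-6-hydroxy-2-methylidene-4-oxo-6-[(2S,3R)-3-methyl-3-[(2S)-2-(tert-butyldimethylsilyloxy)but-3-en-1-yl]oxiran-2-yl]hexanoate | C=C[C@@H](O[Si](C)(C)C(C)(C)C)C[C@@]1(C)O[C@H]1[C@@H](O)CC(=O)[C@@H](OC(C)=O)C(=C)C(=O)OC | intermediate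
18 | 6-O-triethylsilyl ether of 17 (3S,6S) | C=C[C@@H](O[Si](C)(C)C(C)(C)C)C[C@@]1(C)O[C@H]1[C@@H](O[Si](CC)(CC)CC)CC(=O)[C@@H](OC(C)=O)C(=C)C(=O)OC | intermediate
19 | methyl (3S,4S,6S)-3-acetoxy-4-hydroxy-2-methylidene-6-(triethylsilyloxy)-6-[(2S,3R)-3-methyl-3-[(2S)-2-(tert-butyldimethylsilyloxy)but-3-en-1-yl]oxiran-2-yl]hexanoate | C=C[C@@H](O[Si](C)(C)C(C)(C)C)C[C@@]1(C)O[C@H]1[C@@H](O[Si](CC)(CC)CC)C[C@H](O)[C@@H](OC(C)=O)C(=C)C(=O)OC | intermediate
20 | angelic acid, (Z)-2-methylbut-2-enoic acid | C/C=C(/C)C(=O)O | starting material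
21 | angelic 2,4,6-trichlorobenzoic anhydride | C/C=C(/C)C(=O)OC(=O)c1c(Cl)cc(Cl)cc1Cl | intermediate
22 | 4-O-angelate of 19 (3S,4S,6S; germacrane C8 angelate, C9 acetate, C6 OTES) | C=C[C@@H](O[Si](C)(C)C(C)(C)C)C[C@@]1(C)O[C@H]1[C@@H](O[Si](CC)(CC)CC)C[C@H](OC(=O)/C(C)=C\C)[C@@H](OC(C)=O)C(=C)C(=O)OC | intermediate
23 | 6-hydroxy compound from 22 (3S,4S,6S; germacrane C6 alcohol) | C=C[C@@H](O[Si](C)(C)C(C)(C)C)C[C@@]1(C)O[C@H]1[C@@H](O)C[C@H](OC(=O)/C(C)=C\C)[C@@H](OC(C)=O)C(=C)C(=O)OC | intermediate
24 | diethylphosphonoacetic acid | CCOP(=O)(OCC)CC(=O)O | starting material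
25 | 6-O-[(diethoxyphosphoryl)acetyl] ester of 23 (open-chain diene; germacrane 2S,4R,5S,6S,8S,9S) | C=C[C@@H](O[Si](C)(C)C(C)(C)C)C[C@@]1(C)O[C@H]1[C@@H](OC(=O)CP(=O)(OCC)OCC)C[C@H](OC(=O)/C(C)=C\C)[C@@H](OC(C)=O)C(=C)C(=O)OC | intermediate
26 | methyl (1(10)E,2S,4R,5S,6S,8S,9S)-9-acetoxy-8-(angeloyloxy)-2-(tert-butyldimethylsilyloxy)-6-[(diethoxyphosphoryl)acetoxy]-4,5-epoxy-4-methylcyclodec-1(10)-ene-10-carboxylate (germacrane locants) | CCOP(=O)(OCC)CC(=O)O[C@H]2C[C@H](OC(=O)/C(C)=C\C)[C@@H](OC(C)=O)/C(C(=O)OC)=C\[C@@H](O[Si](C)(C)C(C)(C)C)C[C@@]1(C)O[C@@H]21 | intermediate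
27 | the 6-O-[diazo(diethoxyphosphoryl)acetyl] analogue of 26 (C7 methylene) | CCOP(=O)(OCC)C(=[N+]=[N-])C(=O)O[C@H]2C[C@H](OC(=O)/C(C)=C\C)[C@@H](OC(C)=O)/C(C(=O)OC)=C\[C@@H](O[Si](C)(C)C(C)(C)C)C[C@@]1(C)O[C@@H]21 | intermediate
28 | (1(10)E,2S,4R,5S,6S,7R,8S,9S,11S)-11-(diethoxyphosphoryl) 12,6-lactone, trans-fused at C6/C7 (C2 OTBS, C8 angelate, C9 acetate, C14 methyl ester) | CCOP(=O)(OCC)[C@@H]1C(=O)O[C@H]2[C@H]1[C@H](OC(=O)/C(C)=C\C)[C@@H](OC(C)=O)/C(C(=O)OC)=C\[C@@H](O[Si](C)(C)C(C)(C)C)C[C@@]1(C)O[C@@H]21 | intermediate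
29 | 2-O-tert-butyldimethylsilyl ether of the target (11(13)-methylene 12,6-lactone) | C=C1C(=O)O[C@H]2[C@H]1[C@H](OC(=O)/C(C)=C\C)[C@@H](OC(C)=O)/C(C(=O)OC)=C\[C@@H](O[Si](C)(C)C(C)(C)C)C[C@@]1(C)O[C@@H]21 | intermediate
30 | CNP0278274.1, methyl (1(10)E,2S,4R,5S,6S,7R,8S,9S)-9-acetoxy-8-(angeloyloxy)-4,5-epoxy-2-hydroxy-12-oxo-12,6-epoxygermacra-1(10),11(13)-dien-14-oate | C=C1C(=O)O[C@H]2[C@H]1[C@H](OC(=O)/C(C)=C\C)[C@@H](OC(C)=O)/C(C(=O)OC)=C\[C@@H](O)C[C@@]1(C)O[C@@H]21 | target

**Count**

Total steps: 22. Longest linear sequence: 18 (steps 1–7 and 12–22); steps 8–11 run in parallel.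

**Steps most likely to fail**

1. Step 20 (carbene C–H insertion). What may go wrong: capture of the carbene by the epoxide oxygen (oxonium ylide formation, then deoxygenation or rearrangement), insertion into the C7–H bond that leads to cis fusion, or transannular C–H insertion, all governed by a ring conformation that cannot be fixed in advance. A less electrophilic carboxamidate such as Rh2(NHCOCH3)4 is the first adjustment. The fallback takes the insertion out of the macrocycle. It sets out from diene 25: diazo transfer (p-ABSA, DBU) should give the open-chain diazophosphonoacetate F1. Rh2(OAc)4 should then close the lactone in the open chain, where the 1,5 insertion at C7 is free of transannular constraints and the 4,5-trans-disubstituted butanolide is the usual outcome, giving the open-chain α-phosphono lactone F2. Ring-closing metathesis of F2 with the second-generation Hoveyda–Grubbs catalyst, the lactone now serving as a conformational lock, comes back to the route at 28.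

2. Step 18 (ring-closing metathesis). What may go wrong: oligomerisation through the C1 vinyl group, or failure of the loaded carbene to engage the hindered, electron-poor acrylate because of transannular strain on the way to the ten-membered ring. The fallback closes the ring while C8 is still sp2 and before the C6 and C8 esters are in place. It sets out from silyl ether 18: metathesis should give the ten-membered ketone F3, CBS reduction the ring alcohol F4, angeloylation as in step 15 the ring angelate F5, and PPTS in methanol the ring C6 alcohol F6. Esterification of F6 with 24 (DCC, DMAP) comes back to the route at 26.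

3. Step 12 (boron aldol). What may go wrong: poor facial selectivity at the epoxy aldehyde, so that C6 epimers form, or enolisation toward C9 with loss of configuration there. The fallback makes the C6 ester bond with inversion, so that the other epimer becomes usable. It sets out from 15 and 9: the separated 6R aldol F7 is carried through the same silylation (6R silyl ether F8), reduction (6R C8 alcohol F9), angeloylation (6R angelate F10) and desilylation (6R C6 alcohol F11). Mitsunobu esterification of F11 with 24 (PPh3, DIAD) inverts C6 and comes back to the route at 25.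

**Further compounds**

F1 | step 20 | open-chain 6-O-[diazo(diethoxyphosphoryl)acetyl] ester (diazo analogue of 25) | C=C[C@@H](O[Si](C)(C)C(C)(C)C)C[C@@]1(C)O[C@H]1[C@@H](OC(=O)C(=[N+]=[N-])P(=O)(OCC)OCC)C[C@H](OC(=O)/C(C)=C\C)[C@@H](OC(C)=O)C(=C)C(=O)OC
F2 | step 20 | open-chain trans-4,5-disubstituted α-(diethoxyphosphoryl) γ-lactone (6S,7R,11S) bearing both metathesis alkenes | C=C[C@@H](O[Si](C)(C)C(C)(C)C)C[C@@]1(C)O[C@H]1[C@H]2OC(=O)[C@@H](P(=O)(OCC)OCC)[C@@H]2[C@H](OC(=O)/C(C)=C\C)[C@@H](OC(C)=O)C(=C)C(=O)OC
F3 | step 18 | ten-membered C8 ketone (C6 OTES, C9 OAc, C2 OTBS, C1=C10 ester) | CC[Si](CC)(CC)O[C@H]2CC(=O)[C@@H](OC(C)=O)/C(C(=O)OC)=C\[C@@H](O[Si](C)(C)C(C)(C)C)C[C@@]1(C)O[C@@H]21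
F4 | step 18 | ten-membered (8S)-alcohol (C6 OTES) | CC[Si](CC)(CC)O[C@H]2C[C@H](O)[C@@H](OC(C)=O)/C(C(=O)OC)=C\[C@@H](O[Si](C)(C)C(C)(C)C)C[C@@]1(C)O[C@@H]21
F5 | step 18 | ten-membered C8 angelate (C6 OTES) | CC[Si](CC)(CC)O[C@H]2C[C@H](OC(=O)/C(C)=C\C)[C@@H](OC(C)=O)/C(C(=O)OC)=C\[C@@H](O[Si](C)(C)C(C)(C)C)C[C@@]1(C)O[C@@H]21
F6 | step 18 | ten-membered C6 alcohol (C8 angelate, C9 acetate) | O[C@H]2C[C@H](OC(=O)/C(C)=C\C)[C@@H](OC(C)=O)/C(C(=O)OC)=C\[C@@H](O[Si](C)(C)C(C)(C)C)C[C@@]1(C)O[C@@H]21
F7 | step 12 | 6R epimer of aldol 17 | C=C[C@@H](O[Si](C)(C)C(C)(C)C)C[C@@]1(C)O[C@H]1[C@H](O)CC(=O)[C@@H](OC(C)=O)C(=C)C(=O)OC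
F8 | step 12 | 6R epimer of silyl ether 18 | C=C[C@@H](O[Si](C)(C)C(C)(C)C)C[C@@]1(C)O[C@H]1[C@H](O[Si](CC)(CC)CC)CC(=O)[C@@H](OC(C)=O)C(=C)C(=O)OC
F9 | step 12 | 6R epimer of alcohol 19 | C=C[C@@H](O[Si](C)(C)C(C)(C)C)C[C@@]1(C)O[C@H]1[C@H](O[Si](CC)(CC)CC)C[C@H](O)[C@@H](OC(C)=O)C(=C)C(=O)OC
F10 | step 12 | 6R epimer of angelate 22 | C=C[C@@H](O[Si](C)(C)C(C)(C)C)C[C@@]1(C)O[C@H]1[C@H](O[Si](CC)(CC)CC)C[C@H](OC(=O)/C(C)=C\C)[C@@H](OC(C)=O)C(=C)C(=O)OC
F11 | step 12 | 6R epimer of alcohol 23 | C=C[C@@H](O[Si](C)(C)C(C)(C)C)C[C@@]1(C)O[C@H]1[C@H](O)C[C@H](OC(=O)/C(C)=C\C)[C@@H](OC(C)=O)C(=C)C(=O)OC
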